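**Strategy.** Labdane numbering: ring A is C1–C2–C3–C4–C5–C10 and the formyl carbon on C4 is C19. The route rests on reading the β-acetoxy aldehyde array C3(OAc)–C4(CH3)(CHO) as the product of a Lewis-acid 1,2-shift in an epoxy alcohol ester. In the precursor, a trans-fused cycloheptene oxide annulated to a carvone-derived ring B, C19 is still a ring carbon between C3 and C4. Ionising the C19–C4 epoxide at tertiary C4 moves C3 from C19 to C4: the seven-membered ring contracts to ring A, the quaternary C4 stereocentre is set by inversion and the aldehyde is unveiled with the acetate already in place.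

Key step: step 12

Remark: (−)-MIB is assumed to direct vinyl transfer to the Si face of aldehyde 17, as it does in related organozinc additions; if the sense proves opposite, (+)-MIB is used. Labdane numbering is used for all intermediates (C11–C16 = side chain).

## Route

Step 1
Reactants: 1 (S)-(+)-carvone
Product: 3 (5S,6R)-6-methylcarvone (methyl trans to isopropenyl; major epimer expected), via lithium dienolate 2 (not isolated)
Conditions: LiN(iPr)2 (LDA), THF, −78 °C; MeI, −78 → 0 °C
Reagents that add atoms: iodomethane CI
Why: Kinetic α′-deprotonation and enolate C-methylation introduce the future C10 methyl; the new C6 centre (trans isomer expected to predominate) is erased by enolisation in step 2, so its configuration is immaterial.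

Step 2
Reactants: 3 (5S,6R)-6-methylcarvone
Product: 5 (5R,6R)-6-allyl-6-methylcarvone (allyl trans to isopropenyl), via lithium enolate 4 (not isolated)
Conditions: LiN(iPr)2, THF, −78 °C; allyl bromide, −78 °C → rt
Reagents that add atoms: allyl bromide C=CCBr
Why: Enolate alkylation builds the quaternary C10 centre under substrate control, the allyl group entering anti to the adjacent isopropenyl group (established behaviour of 6-substituted carvone enolates), which places the C1 arm trans and the methyl cis to the future C4 carbon as the trans ring fusion requires.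

Step 3
Reactants: 5 (5R,6R)-6-allyl-6-methylcarvone; 6 2-(2-bromoethyl)-2-methyl-1,3-dioxolane
Product: 9 tertiary allylic methyl carbonate (C9 carries the ketal side chain; OCO2Me cis to the C10 methyl), via Grignard reagent 7 (not isolated), via magnesium alkoxide 8 (not isolated)
Conditions: 6, Mg, THF, 25 °C; then 5, LaCl3·2LiCl (30 mol %), THF, −20 → 0 °C; then ClCO2Me, 0 °C → rt
Reagents that add atoms: methyl chloroformate COC(=O)Cl
Why: Lanthanum-assisted 1,2-addition of the Grignard reagent to the hindered enone carbonyl is expected to occur anti to the pseudoaxial C10 methyl, so that the alkoxide oxygen lies cis to that methyl, and in situ O-acylation with the chloroformate turns it into a leaving group for palladium.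

Step 4
Reactants: 9 tertiary allylic methyl carbonate
Product: 11 methyl ketone (ring B with C7=C8; C9–H trans and 3-oxobutyl chain cis to the C10 methyl), via ketal triene 10 (not isolated)
Conditions: Pd(OAc)2 (5 mol %), n-Bu3P (10 mol %), HCO2H, Et3N, THF, 25 → 60 °C; then 1 M HCl, THF, rt
Reagents that add atoms: water O
Why: Tsuji–Mandai hydrogenolysis: zerovalent palladium ionises the carbonate with inversion and the palladium formate transfers hydride to the more substituted allyl terminus C9 on the metal-bearing face, which sets C9 (hydrogen trans, side chain cis to the C10 methyl) and leaves the less substituted C7=C8 alkene, after which aqueous acid hydrolyses the ketal.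

Step 5
Reactants: 12 diethylphosphonoacetic acid; 13 2-(trimethylsilyl)ethanol
Product: 14 2-(trimethylsilyl)ethyl diethylphosphonoacetate
Conditions: DCC, DMAP (cat.), CH2Cl2, 0 °C → rt
Reagents that add atoms: none
Why: Carbodiimide (Steglich) esterification gives the phosphonate with a fluoride-labile ester that survives every later step and can be removed at the end without touching the acetate.

Step 6
Reactants: 11 methyl ketone; 14 2-(trimethylsilyl)ethyl diethylphosphonoacetate
Product: 16 (E)-enoate (complete C11–C16 side chain as its 2-(trimethylsilyl)ethyl ester), via sodium phosphonate anion 15 (not isolated)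
Conditions: NaH, THF, 0 °C; then 11, 0 → 60 °C
Reagents that add atoms: none
Why: Horner–Wadsworth–Emmons olefination of the methyl ketone gives the trisubstituted enoate, the E isomer (ester trans to the longer chain) being expected to predominate and the Z isomer being removed by chromatography.

Step 7
Reactants: 16 (E)-enoate
Product: 17 aldehyde (C10–CH2–CH2–CHO; the aldehyde carbon is C3)
Conditions: PdCl2(PhCN)2 (10 mol %), CuCl2·2H2O (10 mol %), AgNO2 (5 mol %), O2 (1 atm), t-BuOH/MeNO2, rt
Reagents that add atoms: dioxygen O=O
Why: Nitrite-modified aldehyde-selective (anti-Markovnikov) Wacker oxidation acts only on the monosubstituted allyl alkene, whose neopentyl-type environment disfavours attack at the internal carbon, while the 1,1-disubstituted and trisubstituted alkenes are inert.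

Step 8
Reactants: 17 aldehyde
Product: 18 (3R)-allylic alcohol (vinyl carbinol at C3)
Conditions: Zn(CH=CH2)2 (from CH2=CHMgBr and ZnCl2, magnesium salts removed with 1,4-dioxane), (−)-MIB (5 mol %), toluene, −20 → 0 °C; 1 M HCl work-up
Reagents that add atoms: divinylzinc C=C[Zn]C=C
Why: Amino-alcohol-catalysed enantioselective addition of a vinylzinc reagent to the aldehyde sets C3 by catalyst control (Si-face transfer, 3R), the remote ring stereocentres having no influence; this configuration, epimeric to the target, is chosen so that the hydroxyl lies on the face of the C10 methyl and can steer step 10.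

Step 9
Reactants: 18 (3R)-allylic alcohol
Product: 19 trans-fused bicyclic cycloheptenol (seven-membered ring C10–C1–C2–C3(OH)–C19=C4(CH3)–C5; 3R hydroxyl cis to the C10 methyl)
Conditions: second-generation Grubbs catalyst [RuCl2(=CHPh)(H2IMes)(PCy3)] (5 mol %), CH2Cl2 (5 mM), 40 °C
Reagents that add atoms: none
Why: Ring-closing metathesis between the vinyl carbinol and the isopropenyl group closes the trans-fused cycloheptene and creates the trisubstituted C19=C4 alkene, the trisubstituted ring B alkene and the enoate being too hindered or electron-poor to compete; no stereocentre is formed.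

Step 10
Reactants: 19 bicyclic cycloheptenol
Product: 20 syn-epoxy alcohol (C19–C4 epoxide oxygen cis to the C3 hydroxyl and to the C10 methyl)
Conditions: VO(acac)2 (5 mol %), t-BuOOH (1.5 equiv), CH2Cl2, 0 °C → rt
Reagents that add atoms: tert-butyl hydroperoxide CC(C)(C)OO
Why: Hydroxyl-directed vanadium-catalysed epoxidation transfers oxygen within the allylic vanadate to the alkene face syn to the C3 hydroxyl, i.e. the face of the C10 methyl, setting C19 and C4 of the epoxide and sparing the undirected ring B alkene and the enoate.

Step 11
Reactants: 20 syn-epoxy alcohol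
Product: 21 anti-epoxy acetate (3S acetate trans to the epoxide oxygen)
Conditions: PPh3, DIAD, AcOH, THF, 0 °C → rt
Reagents that add atoms: acetic acid CC(=O)O
Why: Mitsunobu esterification inverts C3 by SN2 attack of acetate on the alkoxyphosphonium ion (the syn epoxide cannot assist ionisation), which installs the acetate with the C3 configuration of the target and anti to the epoxide oxygen.

Step 12
Reactants: 21 anti-epoxy acetate
Product: 22 2-(trimethylsilyl)ethyl ester of the target (ring A formed; C3 axial acetate, C4 axial formyl and equatorial methyl)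
Conditions: methylaluminium bis(4-bromo-2,6-di-tert-butylphenoxide) (MABR, 30 mol %), CH2Cl2, −78 → −20 °C
Reagents that add atoms: none
Why: The aluminium Lewis acid binds the epoxide oxygen and the C4–O bond at the tertiary terminus ionises while the C3–C19 ring bond migrates to C4 antiperiplanar to the departing oxygen and the C19 alkoxide collapses to the aldehyde, so C19 leaves the ring and the cycloheptane becomes ring A. The closest known reaction type is the Lewis-acid-promoted semipinacol (Meinwald-type) rearrangement of 2,3-epoxy alcohol silyl ethers and esters to β-oxygenated aldehydes, including ring contractions of cyclic epoxides. Ring A (C1–C2–C3–C4–C5–C10) is closed by a suprafacial 1,2-shift of C3 from C19 to C4, i.e. a ring contraction and not an end-to-end cyclisation. The only new stereocentre, quaternary C4, is set stereospecifically by inversion: C3 enters on the face opposite the epoxide oxygen, which step 10 placed on the face of the C10 methyl, so the formyl group becomes axial and cis to that methyl and the C4 methyl equatorial, while C3 migrates with retention of the configuration installed in step 11. The step needs migration of the acetoxy-bearing carbon to beat hydride shift from C19 and participation by the acetate carbonyl; the bulky aluminium phenoxide favours alkyl over hydride migration in trisubstituted epoxides, and low temperature in a non-nucleophilic medium is meant to limit acyloxonium formation.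

Step 13
Reactants: 22 2-(trimethylsilyl)ethyl ester of the target
Product: 23 target acid CNP0312710.1
Conditions: Bu4NF, THF, 0 °C → rt; cold 0.5 M HCl work-up
Reagents that add atoms: none
Why: Fluoride-induced fragmentation of the 2-(trimethylsilyl)ethyl ester (attack at silicon, loss of ethylene) frees the carboxylic acid without affecting the acetate, the non-enolisable aldehyde or any stereocentre.

## Compound list

1 | (S)-(+)-carvone | CC1=CC[C@@H](CC1=O)C(C)=C | starting material
2 | lithium cross-conjugated dienolate of carvone | CC1=CC[C@@H](C=C1O[Li])C(C)=C | intermediate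
3 | (5S,6R)-6-methylcarvone (methyl trans to isopropenyl) | C[C@H]1C(=O)C(C)=CC[C@@H]1C(C)=C | intermediate
4 | lithium enolate of 6-methylcarvone | CC1=CC[C@@H](C(C)=C1O[Li])C(C)=C | intermediate
5 | (5R,6R)-6-allyl-6-methylcarvone (allyl trans, methyl cis to isopropenyl) | C=CC[C@@]1(C)C(=O)C(C)=CC[C@@H]1C(C)=C | intermediate
6 | 2-(2-bromoethyl)-2-methyl-1,3-dioxolane | BrCCC1(C)OCCO1 | starting material
7 | [2-(2-methyl-1,3-dioxolan-2-yl)ethyl]magnesium bromide | Br[Mg]CCC1(C)OCCO1 | intermediate
8 | bromomagnesium tertiary allylic alkoxide (oxygen cis to the C10 methyl) | C=CC[C@@]1(C)[C@](CCC2(C)OCCO2)(O[Mg]Br)C(C)=CC[C@@H]1C(C)=C | intermediate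
9 | tertiary allylic methyl carbonate (OCO2Me cis to the C10 methyl) | C=CC[C@@]1(C)[C@](CCC2(C)OCCO2)(OC(=O)OC)C(C)=CC[C@@H]1C(C)=C | intermediate
10 | ketal triene (C7=C8; C9–H trans, ketal side chain cis to the C10 methyl) | C=CC[C@@]1(C)[C@H](CCC2(C)OCCO2)C(C)=CC[C@@H]1C(C)=C | intermediate
11 | methyl ketone (3-oxobutyl chain on C9, cis to the C10 methyl) | C=CC[C@@]1(C)[C@H](CCC(C)=O)C(C)=CC[C@@H]1C(C)=C | intermediate
12 | diethylphosphonoacetic acid | OC(=O)CP(=O)(OCC)OCC | starting material
13 | 2-(trimethylsilyl)ethanol | C[Si](C)(C)CCO | starting material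
14 | 2-(trimethylsilyl)ethyl diethylphosphonoacetate | CCOP(=O)(CC(=O)OCC[Si](C)(C)C)OCC | intermediate
15 | sodium salt of phosphonate 14 (carbanion) | CCOP(=O)([CH-]C(=O)OCC[Si](C)(C)C)OCC.[Na+] | intermediate
16 | (E)-enoate: monocyclic ring B with allyl and isopropenyl groups and the full side chain as 2-(trimethylsilyl)ethyl ester | C=CC[C@@]1(C)[C@H](CC/C(C)=C/C(=O)OCC[Si](C)(C)C)C(C)=CC[C@@H]1C(C)=C | intermediate
17 | aldehyde (C10–CH2CH2CHO) | O=CCC[C@@]1(C)[C@H](CC/C(C)=C/C(=O)OCC[Si](C)(C)C)C(C)=CC[C@@H]1C(C)=C | intermediate
18 | (3R)-allylic alcohol (vinyl carbinol) | C=C[C@H](O)CC[C@@]1(C)[C@H](CC/C(C)=C/C(=O)OCC[Si](C)(C)C)C(C)=CC[C@@H]1C(C)=C | intermediate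
19 | trans-fused bicyclic cycloheptenol (3R hydroxyl cis to the C10 methyl; C19=C4 alkene) | O[C@@H]1CC[C@@]2(C)[C@H](CC/C(C)=C/C(=O)OCC[Si](C)(C)C)C(C)=CC[C@@H]2C(C)=C1 | intermediate
20 | syn-epoxy alcohol (epoxide oxygen and 3R hydroxyl both cis to the C10 methyl) | O[C@@H]1CC[C@@]2(C)[C@H](CC/C(C)=C/C(=O)OCC[Si](C)(C)C)C(C)=CC[C@@H]2[C@]3(C)O[C@@H]31 | intermediate
21 | anti-epoxy acetate (3S acetate trans to the epoxide oxygen) | CC(=O)O[C@H]1CC[C@@]2(C)[C@H](CC/C(C)=C/C(=O)OCC[Si](C)(C)C)C(C)=CC[C@@H]2[C@]3(C)O[C@@H]31 | intermediate
22 | 2-(trimethylsilyl)ethyl ester of the target | CC(=O)O[C@H]1CC[C@@]2(C)[C@H](CC/C(C)=C/C(=O)OCC[Si](C)(C)C)C(C)=CC[C@@H]2[C@]1(C)C=O | intermediate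
23 | CNP0312710.1 | CC(=O)O[C@H]1CC[C@@]2(C)[C@H](CC/C(C)=C/C(=O)O)C(C)=CC[C@@H]2[C@]1(C)C=O | target

## Step count and risks

Total step count: 13 (twelve in the main line, one for phosphonate 14).
Longest linear sequence: 12 steps from (S)-carvone (steps 1–4 and 6–13).

Steps most likely to fail:

1. Step 12. Participation of the acetate carbonyl at C19 or C4 (acyloxonium formation), or hydride shift from C19 to C4 to give an α-acetoxy cycloheptanone, may outrun migration of the C3–C19 bond. The fallback switches to the silyl ether variant and sets out from 21. K2CO3, MeOH, 0 °C removes the acetate to give the anti-epoxy alcohol F1. TBSCl, imidazole, DMF gives the tert-butyldimethylsilyl ether F2. Methylaluminium bis(4-bromo-2,6-di-tert-butylphenoxide), CH2Cl2, −78 °C then effects the rearrangement of an epoxy silyl ether, in which the non-participating siloxy-bearing carbon migrates anti, to the β-siloxy aldehyde F3. HF·pyridine, THF gives the β-hydroxy aldehyde F4, and Ac2O, DMAP, pyridine returns to the route at 22.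

2. Step 10. Oxygen transfer within the vanadium alkoxide may be slow because the hydroxyl is pseudoequatorial and the required face is the more hindered one, so oxidation of the allylic alcohol to the enone or loss of facial control can intervene. The fallback delivers the oxygen by an electrophile-induced cyclisation and sets out from 19. Boc2O, DMAP, MeCN gives the tert-butyl carbonate F5. IBr, toluene, −80 °C triggers iodocarbonate cyclisation: the carbonate oxygen is delivered to C4 on the face of the C3 oxygen, iodine adds anti at C19 and the tert-butyl group is lost, giving the iodo cyclic carbonate F6 (the five-membered regioisomer would converge on the same epoxide). K2CO3, MeOH cleaves the carbonate and the freed C4 alkoxide displaces iodide from the back, which returns to the route at 20.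

3. Step 4. Hydride may be transferred to the less hindered allyl terminus C7 (giving the tetrasubstituted C8=C9 alkene), the allylpalladium species may undergo β-hydride elimination to dienes, and any lack of facial control in the Grignard addition is carried into C9. The fallback replaces the hydrogenolysis by a transposition–reduction sequence and sets out from 5. Addition of Grignard reagent 7 with aqueous NH4Cl work-up gives the tertiary allylic alcohol F7. Pyridinium chlorochromate [C5H5NH][CrO3Cl], NaOAc, CH2Cl2 effects oxidative 1,3-transposition to the enone F8. Li, NH3, THF, −78 °C reduces the enone (β-protonation gives the more stable C9 epimer, side chain equatorial and cis to the C10 methyl), and PhNTf2 traps the regiodefined enolate as the enol triflate F9. Pd(OAc)2, PPh3, HCO2H, n-Bu3N, DMF reduces the triflate to 10, which rejoins the route at the acid hydrolysis of step 4.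

Further compounds
F1 | step 12 | anti-epoxy alcohol (3S hydroxyl trans to the epoxide oxygen) | O[C@H]1CC[C@@]2(C)[C@H](CC/C(C)=C/C(=O)OCC[Si](C)(C)C)C(C)=CC[C@@H]2[C@]3(C)O[C@@H]31
F2 | step 12 | tert-butyldimethylsilyl ether of F1 | CC(C)(C)[Si](C)(C)O[C@H]1CC[C@@]2(C)[C@H](CC/C(C)=C/C(=O)OCC[Si](C)(C)C)C(C)=CC[C@@H]2[C@]3(C)O[C@@H]31
F3 | step 12 | β-siloxy aldehyde (ring A formed, C3 OTBS) | CC(C)(C)[Si](C)(C)O[C@H]1CC[C@@]2(C)[C@H](CC/C(C)=C/C(=O)OCC[Si](C)(C)C)C(C)=CC[C@@H]2[C@]1(C)C=O
F4 | step 12 | β-hydroxy aldehyde (C3 OH) | O[C@H]1CC[C@@]2(C)[C@H](CC/C(C)=C/C(=O)OCC[Si](C)(C)C)C(C)=CC[C@@H]2[C@]1(C)C=O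
F5 | step 10 | tert-butyl carbonate of 19 | CC(C)(C)OC(=O)O[C@@H]1CC[C@@]2(C)[C@H](CC/C(C)=C/C(=O)OCC[Si](C)(C)C)C(C)=CC[C@@H]2C(C)=C1
F6 | step 10 | iodo cyclic carbonate (carbonate bridging the C3 and C4 oxygens on the face of the C10 methyl; iodine on C19 on the opposite face) | O=C1O[C@@H]2CC[C@@]3(C)[C@H](CC/C(C)=C/C(=O)OCC[Si](C)(C)C)C(C)=CC[C@@H]3[C@](C)(O1)[C@H]2I
F7 | step 4 | tertiary allylic alcohol (hydroxyl cis to the C10 methyl) | C=CC[C@@]1(C)[C@](CCC2(C)OCCO2)(O)C(C)=CC[C@@H]1C(C)=C
F8 | step 4 | transposed enone (C7 ketone, C8=C9) | C=CC[C@@]1(C)C(CCC2(C)OCCO2)=C(C)C(=O)C[C@@H]1C(C)=C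
F9 | step 4 | enol triflate (C7 OTf, C7=C8; C9–H trans to the C10 methyl) | C=CC[C@@]1(C)[C@H](CCC2(C)OCCO2)C(C)=C(OS(=O)(=O)C(F)(F)F)C[C@@H]1C(C)=C
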